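**Plan**
- Cuts: C11=C12 and C11'=C12' (two Wittig reactions on a commercial C10 dialdehyde), then C6–C7 (Sonogashira) and C6'–C7' (B-alkyl Suzuki–Miyaura), so both end rings come from one (4R)-silyloxy-trimethylcyclohexenyl triflate. That ring is cut between its carbinol carbon and the CH2 next to the gem-dimethyl carbon (C2'–C3' in ring B, C2–C3 in ring A) and at one C1–CH3 bond.
- Forward order: acyclic (3S) keto-enal 9 → six-membered ring by reductive cyclisation with methylation in the same flask (step 5) → enol triflate 14 → C15 phosphonium salts 18 and 23 → C25 aldehyde 27 → C40 target 30.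
- Enabling feature: in each end ring the carbinol carbon C3 and the chain-bearing carbon C6 stand 1,4, with C2 and the gem-dimethyl carbon C1 between them. With C6 as a ketone, C1=C2 is an enone whose β-carbon C2 accepts a ketyl centred on C3, and the enolate left at C1 is where the second methyl group is needed.
- Stereochemistry: an Evans alkylation fixes the methyl-bearing carbon (later C5/C5'). It directs the new carbinol centre (3R and 3'R) in the ring closure and is erased when the enol triflate is made. Alkene geometry comes from (E)-enynol 15, all-E dialdehyde 24, and Wittig reactions followed by thermal Z→E equilibration.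

Key step: step 5

Assumption: any minor trans isomer from step 5 is removed by chromatography at 11 or 12; either C6 epimer of the (4R) carbinol serves, because C6 becomes sp2 in step 7.

**Step 1**
Reactants: 1 (4R)-4-benzyl-3-propanoyl-1,3-oxazolidin-2-one; 2 1-bromo-3-methylbut-2-ene
Product: 4 (4R)-4-benzyl-3-[(2S)-2,5-dimethylhex-4-enoyl]-1,3-oxazolidin-2-one, via sodium enolate 3 (not isolated)
Conditions: NaN(SiMe3)2, THF, −78 °C; then 2, −78 → −30 °C
Reagents that add atoms: none
Why: Evans asymmetric alkylation, in which the chelated Z-enolate is alkylated by the allylic bromide on the face opposite the benzyl group, should set the (S) methyl-bearing centre.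

**Step 2**
Reactants: 4 (4R)-4-benzyl-3-[(2S)-2,5-dimethylhex-4-enoyl]-1,3-oxazolidin-2-one
Product: 5 (2S)-N-methoxy-N,2,5-trimethylhex-4-enamide
Conditions: MeNH(OMe)·HCl, AlMe3, CH2Cl2, 0 °C → rt
Reagents that add atoms: N,O-dimethylhydroxylamine hydrochloride, CNOC.Cl
Why: Aluminium amide transamination to the Weinreb amide should remove the auxiliary without touching the α-centre.

**Step 3**
Reactants: 5 (2S)-N-methoxy-N,2,5-trimethylhex-4-enamide; 6 isopropenylmagnesium bromide
Product: 7 (4S)-2,4,7-trimethylocta-1,6-dien-3-one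
Conditions: THF, −20 → 0 °C; cold aq. NH4Cl
Reagents that add atoms: none
Why: Grignard addition to a Weinreb amide stops at the chelated adduct, so the α-methyl enone should be released only on work-up, without over-addition or epimerisation.

**Step 4**
Reactants: 7 (4S)-2,4,7-trimethylocta-1,6-dien-3-one
Product: 9 (3S)-3,5-dimethyl-4-oxohex-5-enal, via ozonide 8 (not isolated)
Conditions: O3/O2, CH2Cl2, −78 °C, Sudan Red 7B end-point; then PPh3, −78 °C → rt
Reagents that add atoms: ozone, [O-][O+]=O
Why: Criegee ozonolysis with reductive work-up should cleave the electron-rich trisubstituted alkene well before the electron-poor enone alkene.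

**Step 5**
Reactants: 9 (3S)-3,5-dimethyl-4-oxohex-5-enal
Product: 11 (4R,6S)-4-hydroxy-2,2,6-trimethylcyclohexan-1-one, via cyclised samarium enolate 10 (not isolated)
Conditions: SmI2 (2.1 equiv), HMPA, THF, −78 °C, slow addition of 9 at high dilution, no proton source; then MeI (excess), −78 °C → rt; aq. NH4Cl
Reagents that add atoms: iodomethane, CI
Why: Proposed new method: SmI2 reduces the aldehyde (or the enone, which converges on the same bond) to a ketyl that adds to the unsubstituted β-carbon of the s-trans α-methyl enone, joining the carbinol carbon to the CH2 that ends up next to the gem-dimethyl carbon; a second electron turns the α-keto radical into the trivalent samarium enolate 10, which exists only on the C1 side and is C-methylated there by MeI to give the quaternary carbon. The closest known reaction types are the SmI2 ketyl–olefin reductive cyclisation of aldehydes onto enones or enoates and the Stork reductive alkylation of enones through regiospecific enolates; the new element is their combination, with alkylation of a samarium enolate at a fully substituted carbon. The carbocycle closes by 6-endo-trig radical addition. The new carbinol centre is controlled by the methyl-bearing centre from step 1: in the chair-like transition state the methyl group and the samarium-bound oxygen should both sit pseudo-equatorial, giving the cis (4R,6S) product, while the methylated carbon carries two identical methyl groups and is no stereocentre. The step needs cis facial selectivity, C- over O-methylation and no protonation of the enolate; the existing stereocentre, the soft electrophile in HMPA and aprotic conditions are meant to secure these, and any trans isomer must be removed because it would lead to the enantiomeric triflate.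

**Step 6**
Reactants: 11 (4R,6S)-4-hydroxy-2,2,6-trimethylcyclohexan-1-one
Product: 12 (4R,6S)-2,2,6-trimethyl-4-(triethylsilyloxy)cyclohexan-1-one
Conditions: Et3SiCl, imidazole, DMF, 0 °C → rt
Reagents that add atoms: chlorotriethylsilane, CC[Si](Cl)(CC)CC
Why: Standard silylation of the secondary alcohol should protect it for the enolisation and the cross-couplings.

**Step 7**
Reactants: 12 (4R,6S)-2,2,6-trimethyl-4-(triethylsilyloxy)cyclohexan-1-one
Product: 14 (4R)-2,6,6-trimethyl-4-(triethylsilyloxy)cyclohex-1-en-1-yl trifluoromethanesulfonate, via lithium enolate 13 (not isolated)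
Conditions: LiN(i-Pr)2, THF, −78 → 0 °C; then PhNTf2, −78 °C → rt
Reagents that add atoms: N-phenylbis(trifluoromethanesulfonimide), O=S(=O)(N(c1ccccc1)S(=O)(=O)C(F)(F)F)C(F)(F)F
Why: The ketone has a single enolisable α-position, so enolate O-triflation should give the tetrasubstituted enol triflate regiospecifically and erase the relay centre, leaving only the (4R) carbinol.

**Step 8**
Reactants: 14 (4R)-2,6,6-trimethyl-4-(triethylsilyloxy)cyclohex-1-en-1-yl trifluoromethanesulfonate; 15 (2E)-3-methylpent-2-en-4-yn-1-ol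
Product: 16 (2E)-3-methyl-5-[(4R)-2,6,6-trimethyl-4-(triethylsilyloxy)cyclohex-1-en-1-yl]pent-2-en-4-yn-1-ol
Conditions: Pd(PPh3)4 (cat.), CuI (cat.), i-Pr2NH, DMF, rt → 45 °C
Reagents that add atoms: none
Why: Sonogashira coupling of the enol triflate with the terminal alkyne should install the 7,8-triple bond with the E alkene of 15 unchanged.

**Step 9**
Reactants: 16 (2E)-3-methyl-5-[(4R)-2,6,6-trimethyl-4-(triethylsilyloxy)cyclohex-1-en-1-yl]pent-2-en-4-yn-1-ol
Product: 18 {(2E)-5-[(4R)-4-hydroxy-2,6,6-trimethylcyclohex-1-en-1-yl]-3-methylpent-2-en-4-yn-1-yl}triphenylphosphonium bromide, via desilylated diol 17 (not isolated)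
Conditions: PPh3·HBr, MeOH, 0 °C → rt
Reagents that add atoms: triphenylphosphine hydrobromide, Br.c1ccc(cc1)P(c1ccccc1)c1ccccc1
Why: Acidic methanolysis should cleave the triethylsilyl ether, and the primary allylic alcohol should be converted into the phosphonium salt by acid-mediated substitution at the unhindered allylic terminus.

**Step 10**
Reactants: 15 (2E)-3-methylpent-2-en-4-yn-1-ol
Product: 19 (2E)-3-methylpenta-2,4-dien-1-ol
Conditions: H2 (1 atm), Pd/CaCO3 poisoned with Pb(OAc)2 (Lindlar catalyst), quinoline, EtOAc, 0 °C, stopped after one equivalent of H2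
Reagents that add atoms: none
Why: Lindlar semihydrogenation should reduce the terminal alkyne to the vinyl group and leave the E trisubstituted alkene untouched.

**Step 11**
Reactants: 19 (2E)-3-methylpenta-2,4-dien-1-ol; 14 (4R)-2,6,6-trimethyl-4-(triethylsilyloxy)cyclohex-1-en-1-yl trifluoromethanesulfonate
Product: 21 (2E)-3-methyl-5-[(4R)-2,6,6-trimethyl-4-(triethylsilyloxy)cyclohex-1-en-1-yl]pent-2-en-1-ol, via alkylborane 20 (not isolated)
Conditions: 9-borabicyclo[3.3.1]nonane (2.2 equiv), THF, 0 °C → rt; then 14, Pd(dppf)Cl2 (cat.), AsPh3, aq. Cs2CO3, DMF, 50 °C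
Reagents that add atoms: none
Why: Anti-Markovnikov hydroboration of the terminal vinyl group followed by B-alkyl Suzuki–Miyaura coupling with the enol triflate should give the saturated C7'–C8' link on a regiodefined tetrasubstituted ring alkene.

**Step 12**
Reactants: 21 (2E)-3-methyl-5-[(4R)-2,6,6-trimethyl-4-(triethylsilyloxy)cyclohex-1-en-1-yl]pent-2-en-1-ol
Product: 23 {(2E)-5-[(4R)-4-hydroxy-2,6,6-trimethylcyclohex-1-en-1-yl]-3-methylpent-2-en-1-yl}triphenylphosphonium bromide, via desilylated diol 22 (not isolated)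
Conditions: PPh3·HBr, MeOH, 0 °C → rt
Reagents that add atoms: triphenylphosphine hydrobromide, Br.c1ccc(cc1)P(c1ccccc1)c1ccccc1
Why: As in step 9, acidic methanolysis of the silyl ether and substitution of the allylic alcohol by triphenylphosphine at the primary terminus should give the salt with the E trisubstituted alkene.

**Step 13**
Reactants: 23 {(2E)-5-[(4R)-4-hydroxy-2,6,6-trimethylcyclohex-1-en-1-yl]-3-methylpent-2-en-1-yl}triphenylphosphonium bromide; 24 (2E,4E,6E)-2,7-dimethylocta-2,4,6-trienedial
Product: 27 (2E,4E,6E,8E,10E)-13-[(4R)-4-hydroxy-2,6,6-trimethylcyclohex-1-en-1-yl]-2,7,11-trimethyltrideca-2,4,6,8,10-pentaenal, via phosphorus ylide 25 (not isolated), via (8Z)-aldehyde 26 (not isolated)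
Conditions: NaOMe, 24 (3 equiv), CH2Cl2/MeOH, 0 °C → rt; then heptane, 85 °C, dark, argon
Reagents that add atoms: none
Why: Wittig olefination of one aldehyde group of the excess symmetric dialdehyde should form the C11'=C12' alkene, and heating should convert the strained Z isomer into the E isomer.

**Step 14**
Reactants: 18 {(2E)-5-[(4R)-4-hydroxy-2,6,6-trimethylcyclohex-1-en-1-yl]-3-methylpent-2-en-4-yn-1-yl}triphenylphosphonium bromide; 27 (2E,4E,6E,8E,10E)-13-[(4R)-4-hydroxy-2,6,6-trimethylcyclohex-1-en-1-yl]-2,7,11-trimethyltrideca-2,4,6,8,10-pentaenal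
Product: 30 (3R,3'R)-all-E-7,8-didehydro-7',8'-dihydro-β,β-carotene-3,3'-diol, via phosphorus ylide 28 (not isolated), via (11Z)-isomer 29 (not isolated)
Conditions: NaOMe, CH2Cl2/MeOH, 0 °C → rt; then EtOH, 70 °C, dark, argon; crystallisation
Reagents that add atoms: none
Why: The second Wittig olefination should close the C40 chain at C11=C12, and mild heating should turn the hindered 11Z isomer into the all-E target; the acetylenic fragment is attached last so that its 9E alkene is heated only once.

**Compound list**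
1 | (4R)-4-benzyl-3-propanoyl-1,3-oxazolidin-2-one | CCC(=O)N1[C@H](Cc2ccccc2)COC1=O | starting material
2 | 1-bromo-3-methylbut-2-ene | CC(C)=CCBr | starting material
3 | sodium (Z)-enolate of 1 (not isolated) | C/C=C(\O[Na])N1[C@H](Cc2ccccc2)COC1=O | intermediate
4 | (4R)-4-benzyl-3-[(2S)-2,5-dimethylhex-4-enoyl]-1,3-oxazolidin-2-one | CC(C)=CC[C@H](C)C(=O)N1[C@H](Cc2ccccc2)COC1=O | intermediate
5 | (2S)-N-methoxy-N,2,5-trimethylhex-4-enamide | CC(C)=CC[C@H](C)C(=O)N(C)OC | intermediate
6 | isopropenylmagnesium bromide | C=C(C)[Mg]Br | starting material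
7 | (4S)-2,4,7-trimethylocta-1,6-dien-3-one | CC(C)=CC[C@H](C)C(=O)C(C)=C | intermediate
8 | (4S)-5-(5,5-dimethyl-1,2,4-trioxolan-3-yl)-2,4-dimethylpent-1-en-3-one (ozonide, not isolated, epimers at the ring carbon) | CC1(C)OOC(C[C@H](C)C(=O)C(C)=C)O1 | intermediate
9 | (3S)-3,5-dimethyl-4-oxohex-5-enal | O=CC[C@H](C)C(=O)C(C)=C | intermediate
10 | cyclised samarium enolate: diiodosamarium enolate and alkoxide of the 4-oxy-2,6-dimethylcyclohexene ring (not isolated) | C[C@H]1C[C@@H](O[Sm](I)I)CC(C)=C1O[Sm](I)I | intermediate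
11 | (4R,6S)-4-hydroxy-2,2,6-trimethylcyclohexan-1-one | O=C1[C@@H](C)C[C@@H](O)CC1(C)C | intermediate
12 | (4R,6S)-2,2,6-trimethyl-4-(triethylsilyloxy)cyclohexan-1-one | O=C1[C@@H](C)C[C@@H](O[Si](CC)(CC)CC)CC1(C)C | intermediate
13 | lithium enolate of 12 (not isolated) | CC1=C(O[Li])C(C)(C)C[C@H](O[Si](CC)(CC)CC)C1 | intermediate
14 | (4R)-2,6,6-trimethyl-4-(triethylsilyloxy)cyclohex-1-en-1-yl trifluoromethanesulfonate | CC1=C(OS(=O)(=O)C(F)(F)F)C(C)(C)C[C@H](O[Si](CC)(CC)CC)C1 | intermediate
15 | (2E)-3-methylpent-2-en-4-yn-1-ol | C#C/C(C)=C/CO | starting material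
16 | (2E)-3-methyl-5-[(4R)-2,6,6-trimethyl-4-(triethylsilyloxy)cyclohex-1-en-1-yl]pent-2-en-4-yn-1-ol | CC1=C(C#C/C(C)=C/CO)C(C)(C)C[C@H](O[Si](CC)(CC)CC)C1 | intermediate
17 | (2E)-5-[(4R)-4-hydroxy-2,6,6-trimethylcyclohex-1-en-1-yl]-3-methylpent-2-en-4-yn-1-ol (not isolated) | CC1=C(C#C/C(C)=C/CO)C(C)(C)C[C@H](O)C1 | intermediate
18 | {(2E)-5-[(4R)-4-hydroxy-2,6,6-trimethylcyclohex-1-en-1-yl]-3-methylpent-2-en-4-yn-1-yl}triphenylphosphonium bromide | CC1=C(C#C/C(C)=C/C[P+](c2ccccc2)(c2ccccc2)c2ccccc2)C(C)(C)C[C@H](O)C1.[Br-] | intermediate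
19 | (2E)-3-methylpenta-2,4-dien-1-ol | C=C/C(C)=C/CO | intermediate
20 | 9-[(3E)-5-(9-borabicyclo[3.3.1]nonan-9-yloxy)-3-methylpent-3-en-1-yl]-9-borabicyclo[3.3.1]nonane (not isolated) | B1(CC/C(C)=C/COB2C3CCCC2CCC3)C2CCCC1CCC2 | intermediate
21 | (2E)-3-methyl-5-[(4R)-2,6,6-trimethyl-4-(triethylsilyloxy)cyclohex-1-en-1-yl]pent-2-en-1-ol | OC/C=C(\C)CCC1=C(C)C[C@@H](O[Si](CC)(CC)CC)CC1(C)C | intermediate
22 | (2E)-5-[(4R)-4-hydroxy-2,6,6-trimethylcyclohex-1-en-1-yl]-3-methylpent-2-en-1-ol (not isolated) | OC/C=C(\C)CCC1=C(C)C[C@@H](O)CC1(C)C | intermediate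
23 | {(2E)-5-[(4R)-4-hydroxy-2,6,6-trimethylcyclohex-1-en-1-yl]-3-methylpent-2-en-1-yl}triphenylphosphonium bromide | C(/C=C(\C)CCC1=C(C)C[C@@H](O)CC1(C)C)[P+](c1ccccc1)(c1ccccc1)c1ccccc1.[Br-] | intermediate
24 | (2E,4E,6E)-2,7-dimethylocta-2,4,6-trienedial | O=C/C(C)=C/C=C/C=C(\C)C=O | starting material
25 | phosphorus ylide of 23 (not isolated) | C(/C=C(\C)CCC1=C(C)C[C@@H](O)CC1(C)C)=P(c1ccccc1)(c1ccccc1)c1ccccc1 | intermediate
26 | (2E,4E,6E,8Z,10E)-isomer of 27 (not isolated) | O=C/C(C)=C/C=C/C=C(C)/C=C\C=C(/C)CCC1=C(C)C[C@@H](O)CC1(C)C | intermediate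
27 | (2E,4E,6E,8E,10E)-13-[(4R)-4-hydroxy-2,6,6-trimethylcyclohex-1-en-1-yl]-2,7,11-trimethyltrideca-2,4,6,8,10-pentaenal | O=C/C(C)=C/C=C/C=C(C)/C=C/C=C(\C)CCC1=C(C)C[C@@H](O)CC1(C)C | intermediate
28 | phosphorus ylide of 18 (not isolated) | CC1=C(C#C/C(C)=C/C=P(c2ccccc2)(c2ccccc2)c2ccccc2)C(C)(C)C[C@H](O)C1 | intermediate
29 | (11Z)-isomer of 30 (not isolated) | CC1=C(C#C/C(C)=C/C=C\C(C)=C\C=C\C=C(C)\C=C\C=C(/C)CCC2=C(C)C[C@@H](O)CC2(C)C)C(C)(C)C[C@H](O)C1 | intermediate
30 | (3R,3'R)-all-E-7,8-didehydro-7',8'-dihydro-β,β-carotene-3,3'-diol | CC1=C(C#C/C(C)=C/C=C/C(C)=C/C=C/C=C(C)/C=C/C=C(\C)CCC2=C(C)C[C@@H](O)CC2(C)C)C(C)(C)C[C@H](O)C1 | target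

**Step count and risks**
Total steps: 14. Longest linear sequence: 11 steps (steps 1–7 and 11–14).

Steps most likely to fail:

1. Step 5 (the step proposed as a new method). The trivalent samarium enolate may be protonated or may not take up the methyl group at the fully substituted carbon, the enone may undergo simple conjugate reduction without ring closure, and facial selectivity in the ring closure may be modest. The fallback closes the same bond with reversed polarity by known chemistry; it sets out from 7 and returns at 11. Rhodium-catalysed conjugate hydrosilylation of 7 (RhCl(PPh3)3, Et3SiH) should give the regiodefined silyl enol ether triethyl{[(4S)-2,4,7-trimethylocta-2,6-dien-3-yl]oxy}silane F1. A Mukaiyama aldol reaction with aqueous formaldehyde (Sc(OTf)3) should give (4S)-1-hydroxy-2,2,4,7-tetramethyloct-6-en-3-one F2, which already holds the gem-dimethyl carbon. PPh3, I2 and imidazole in warm toluene should give (4S)-1-iodo-2,2,4,7-tetramethyloct-6-en-3-one F3. Ozonolysis with PPh3 work-up, through the ozonide F4, should give (3S)-6-iodo-3,5,5-trimethyl-4-oxohexanal F5. CrCl2 with catalytic cobalt phthalocyanine in DMF (Takai alkylchromium addition, selective for aldehydes over ketones) should form the alkylchromium species F6, which adds to the aldehyde and gives 11. In this closure the axial methyl of the preformed gem-dimethyl carbon forces the aldehyde oxygen equatorial, so the cis isomer is expected.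

2. Step 11. Transmetalation of the alkylborane onto the hindered tetrasubstituted enol triflate may be slow, so that triflate hydrolysis and protodeboronation compete. The fallback moves the hindered coupling to a small sp2 partner; it sets out from 14 and returns at 21. Stille coupling of 14 with tributyl(vinyl)stannane (Pd(PPh3)4, LiCl, THF, reflux) should give triethyl{[(1R)-4-ethenyl-3,5,5-trimethylcyclohex-3-en-1-yl]oxy}silane F7. Hydroboration of its terminal vinyl group with 9-borabicyclo[3.3.1]nonane should give 9-{2-[(4R)-2,6,6-trimethyl-4-(triethylsilyloxy)cyclohex-1-en-1-yl]ethyl}-9-borabicyclo[3.3.1]nonane F8. Suzuki–Miyaura coupling of F8 with the unhindered (E)-3-iodobut-2-en-1-ol (Pd(dppf)Cl2, aq. base) should form the C8'–C9' bond and give 21.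

3. Step 14. The 9E geometry next to the triple bond may be lost through the delocalised allyl cation in step 9 or the ylide in step 14, and Z→E correction at C11=C12 may be incomplete. The fallback reverses the roles of the partners so that the acetylenic fragment is never an allyl cation or ylide; it sets out from 16 and 27 and returns at 30. MnO2 oxidation of 16 should give (2E)-3-methyl-5-[(4R)-2,6,6-trimethyl-4-(triethylsilyloxy)cyclohex-1-en-1-yl]pent-2-en-4-ynal F9. NaBH4 reduction of 27 should give the C25 allylic alcohol F10, and PPh3·HBr the C25 phosphonium bromide F11. Its ylide F12 (NaOMe) should condense with F9 to give the 3-O-triethylsilyl ether of the target F13. Pyridinium p-toluenesulfonate in MeOH should then remove the silyl group and give 30.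

**Further compounds**
F1 | step 5 | triethyl{[(4S)-2,4,7-trimethylocta-2,6-dien-3-yl]oxy}silane | CC(C)=CC[C@H](C)C(O[Si](CC)(CC)CC)=C(C)C
F2 | step 5 | (4S)-1-hydroxy-2,2,4,7-tetramethyloct-6-en-3-one | CC(C)=CC[C@H](C)C(=O)C(C)(C)CO
F3 | step 5 | (4S)-1-iodo-2,2,4,7-tetramethyloct-6-en-3-one | CC(C)=CC[C@H](C)C(=O)C(C)(C)CI
F4 | step 5 | (4S)-5-(5,5-dimethyl-1,2,4-trioxolan-3-yl)-1-iodo-2,2,4-trimethylpentan-3-one | CC1(C)OOC(C[C@H](C)C(=O)C(C)(C)CI)O1
F5 | step 5 | (3S)-6-iodo-3,5,5-trimethyl-4-oxohexanal | O=CC[C@H](C)C(=O)C(C)(C)CI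
F6 | step 5 | dichloro[(4S)-2,2,4-trimethyl-3,6-dioxohexyl]chromium | O=CC[C@H](C)C(=O)C(C)(C)C[Cr](Cl)Cl
F7 | step 11 | triethyl{[(1R)-4-ethenyl-3,5,5-trimethylcyclohex-3-en-1-yl]oxy}silane | C=CC1=C(C)C[C@@H](O[Si](CC)(CC)CC)CC1(C)C
F8 | step 11 | 9-{2-[(4R)-2,6,6-trimethyl-4-(triethylsilyloxy)cyclohex-1-en-1-yl]ethyl}-9-borabicyclo[3.3.1]nonane | B1(CCC2=C(C)C[C@@H](O[Si](CC)(CC)CC)CC2(C)C)C2CCCC1CCC2
F9 | step 14 | (2E)-3-methyl-5-[(4R)-2,6,6-trimethyl-4-(triethylsilyloxy)cyclohex-1-en-1-yl]pent-2-en-4-ynal | CC1=C(C#C/C(C)=C/C=O)C(C)(C)C[C@H](O[Si](CC)(CC)CC)C1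
F10 | step 14 | (2E,4E,6E,8E,10E)-13-[(4R)-4-hydroxy-2,6,6-trimethylcyclohex-1-en-1-yl]-2,7,11-trimethyltrideca-2,4,6,8,10-pentaen-1-ol | OC/C(C)=C/C=C/C=C(C)/C=C/C=C(\C)CCC1=C(C)C[C@@H](O)CC1(C)C
F11 | step 14 | {(2E,4E,6E,8E,10E)-13-[(4R)-4-hydroxy-2,6,6-trimethylcyclohex-1-en-1-yl]-2,7,11-trimethyltrideca-2,4,6,8,10-pentaen-1-yl}triphenylphosphonium bromide | C(/C(C)=C/C=C/C=C(C)/C=C/C=C(\C)CCC1=C(C)C[C@@H](O)CC1(C)C)[P+](c1ccccc1)(c1ccccc1)c1ccccc1.[Br-]
F12 | step 14 | phosphorus ylide of F11 | C(/C(C)=C/C=C/C=C(C)/C=C/C=C(\C)CCC1=C(C)C[C@@H](O)CC1(C)C)=P(c1ccccc1)(c1ccccc1)c1ccccc1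
F13 | step 14 | 3-O-triethylsilyl ether of 30 (silyl group on the acetylenic end ring) | CC1=C(C#C/C(C)=C/C=C/C(C)=C/C=C/C=C(C)/C=C/C=C(\C)CCC2=C(C)C[C@@H](O)CC2(C)C)C(C)(C)C[C@H](O[Si](CC)(CC)CC)C1
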